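1. Numbering: ring O1–O2–C3–C4–C5–C6; C3 carries Cα of the propanoic acid, C6 carries CH3 and the chain C1'H2–C2'H=C3'H–C4'(CH3)(OH)–CH2CH2–(2,6,6-trimethylcyclohexenyl).
2. Retrosynthetic cuts, in order: CO2H back to a silyl-protected CH2OH; the C2'=C3' alkene by cross-metathesis (C2' then back to an aldehyde and a CH2OH); the O1–C6 bond; the O2–C3 bond.
3. Enabling feature: C6 is a tertiary peroxy carbon whose arm C1'–C2' can end in oxygen, so C6–C1'–C2'–O is stored as a 2,2-disubstituted oxetane that a C3–OOH, tethered through C4 and C5, opens 6-exo; C2'–C1'–C6(CH3)–C5–C4–C3–Cα(CH3)–C(carboxyl) is the ten-carbon skeleton of linalool.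
4. Forward order: (R)-linalool → allylic oxidation, silylation → oxetane → hydroboration → nosylate → hydroperoxide → 1,2-dioxane (the only ring closed; the cyclohexene comes with dihydro-β-ionone) → allyl dioxane → cross-metathesis with the tertiary vinyl carbinol → desilylation, oxidation to the acid.
5. Stereochemistry: C6 from (R)-linalool, inverted once in the ring closure; C3 and Cα from syn hydroboration of the E alkene with IpcBH2, C3 then inverted by hydrogen peroxide; C4' from a Sharpless epoxidation; the E alkene from metathesis.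

Key step: step 8

Remark: commercial (R)-(−)-linalool is taken to be of high enantiomeric purity, and the facial sense of IpcBH2 in step 5 is assigned by analogy with simple trisubstituted alkenes.
Abbreviations: TBDPS = tert-butyldiphenylsilyl; Ns = 4-nitrobenzenesulfonyl; Ipc = isopinocampheyl; 9-BBN = 9-borabicyclo[3.3.1]nonane. Dioxane locants in the names follow the numbering of line 1.

Step 1
Reactants: 1 (R)-linalool
Product: 2 (2E,6R)-2,6-dimethylocta-2,7-diene-1,6-diol
Conditions: SeO2 (0.2 equiv), tBuOOH (70% aq.), salicylic acid (cat.), CH2Cl2, rt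
Reagents that add atoms: selenium dioxide, O=[Se]=O (delivers the oxygen); tert-butyl hydroperoxide, CC(C)(C)OO (stoichiometric oxygen source)
Why: Catalytic SeO2 allylic oxidation (ene reaction, then [2,3]-sigmatropic shift) is selective for the E methyl group of a trisubstituted alkene, while the vinyl group, which has no allylic hydrogen, and the carbinol stereocentre are not involved.

Step 2
Reactants: 2 (2E,6R)-2,6-dimethylocta-2,7-diene-1,6-diol
Product: 3 (3R,6E)-8-(tert-butyldiphenylsilyloxy)-3,7-dimethylocta-1,6-dien-3-ol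
Conditions: TBDPSCl, imidazole, CH2Cl2, 0 °C
Reagents that add atoms: tert-butyldiphenylsilyl chloride, CC(C)(C)[Si](Cl)(c1ccccc1)c1ccccc1
Why: Silylation with the bulky chlorosilane takes the primary allylic hydroxyl and leaves the tertiary one free.

Step 3
Reactants: 3 (3R,6E)-8-(tert-butyldiphenylsilyloxy)-3,7-dimethylocta-1,6-dien-3-ol
Product: 5 (3R,6E)-8-(tert-butyldiphenylsilyloxy)-3,7-dimethyloct-6-ene-1,3-diol, via B-alkyl-9-BBN adduct 4 (not isolated)
Conditions: 9-BBN (2.5 equiv), THF, 0 °C → rt; then NaOH, H2O2, 0 °C → rt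
Reagents that add atoms: hydrogen peroxide, OO (oxygen of the new hydroxyl); 9-BBN, B1C2CCCC1CCC2 (boron in 4 only)
Why: Hydroboration–oxidation with 9-BBN is anti-Markovnikov and strongly prefers the monosubstituted vinyl group over the trisubstituted, allylically oxygenated alkene, and the carbinol stereocentre is untouched.

Step 4
Reactants: 5 (3R,6E)-8-(tert-butyldiphenylsilyloxy)-3,7-dimethyloct-6-ene-1,3-diol
Product: 7 (2R)-2-[(3E)-5-(tert-butyldiphenylsilyloxy)-4-methylpent-3-en-1-yl]-2-methyloxetane, via primary tosylate 6 (not isolated)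
Conditions: nBuLi (1.0 equiv), THF, −78 → 0 °C; TsCl (1.0 equiv), 0 °C; then KOtBu (1.2 equiv), 0 °C → rt
Reagents that add atoms: p-toluenesulfonyl chloride, Cc1ccc(cc1)S(=O)(=O)Cl (tosyl group in 6 only; nothing of it remains in 7)
Why: Sulfonylation of the primary alkoxide followed by intramolecular Williamson etherification (4-exo-tet) by the tertiary alkoxide closes the oxetane without breaking a bond at the stereocentre, so the linalool configuration is carried over unchanged.

Step 5
Reactants: 7 (2R)-2-[(3E)-5-(tert-butyldiphenylsilyloxy)-4-methylpent-3-en-1-yl]-2-methyloxetane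
Product: 9 (2S,3R)-1-(tert-butyldiphenylsilyloxy)-2-methyl-5-[(2R)-2-methyloxetan-2-yl]pentan-3-ol, via isopinocampheyl alkylborane 8 (not isolated)
Conditions: IpcBH2 [from (−)-α-pinene, BF3-free solution] (1.5 equiv), Et2O, −25 °C; then NaOH, H2O2, 0 °C → rt
Reagents that add atoms: hydrogen peroxide, OO (oxygen of the new hydroxyl); monoisopinocampheylborane, C[C@@H]1[C@@H](B)C[C@H]2C[C@@H]1C2(C)C (boron and Ipc group in 8 only)
Why: Brown asymmetric hydroboration places boron on the less substituted C3, syn addition across the E alkene fixes the anti relation of the C3 oxygen and the Cα methyl, the reagent antipode from (−)-α-pinene is chosen to give 3R (sense taken from simple trisubstituted alkenes), and the oxidation proceeds with retention.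

Step 6
Reactants: 9 (2S,3R)-1-(tert-butyldiphenylsilyloxy)-2-methyl-5-[(2R)-2-methyloxetan-2-yl]pentan-3-ol
Product: 10 (2S,3R)-1-(tert-butyldiphenylsilyloxy)-2-methyl-5-[(2R)-2-methyloxetan-2-yl]pentan-3-yl 4-nitrobenzenesulfonate
Conditions: NsCl, Et3N, DMAP (cat.), CH2Cl2, 0 °C
Reagents that add atoms: 4-nitrobenzenesulfonyl chloride, O=S(=O)(Cl)c1ccc(cc1)[N+](=O)[O-]
Why: DMAP-catalysed sulfonylation occurs at oxygen with retention at C3 and gives a leaving group reactive enough for substitution at a β-branched carbon, while the basic medium keeps the oxetane intact.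

Step 7
Reactants: 10 (2S,3R)-1-(tert-butyldiphenylsilyloxy)-2-methyl-5-[(2R)-2-methyloxetan-2-yl]pentan-3-yl 4-nitrobenzenesulfonate
Product: 11 (2S,3S)-1-(tert-butyldiphenylsilyloxy)-3-hydroperoxy-2-methyl-5-[(2R)-2-methyloxetan-2-yl]pentane
Conditions: 50% aq. H2O2 (large excess), KOH, MeOH–THF, 0 °C → rt
Reagents that add atoms: hydrogen peroxide, OO
Why: SN2 displacement of a secondary sulfonate by the hydroperoxide anion, a strong alpha-effect nucleophile, inverts C3 to S, and the oxetane is inert to base.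

Step 8
Reactants: 11 (2S,3S)-1-(tert-butyldiphenylsilyloxy)-3-hydroperoxy-2-methyl-5-[(2R)-2-methyloxetan-2-yl]pentane
Product: 12 (3S,6S)-6-(2-hydroxyethyl)-6-methyl-3-[(2S)-1-(tert-butyldiphenylsilyloxy)propan-2-yl]-1,2-dioxane
Conditions: Yb(OTf)3 (10 mol %), Et2O, 0 °C → rt
Reagents that add atoms: none
Why: The oxophilic Lewis acid binds the oxetane oxygen, and the terminal oxygen of the C3 hydroperoxide attacks the tertiary carbon C6 from the side opposite the departing oxygen, forming O1–C6 and releasing the former oxetane oxygen as the C2' hydroxyl. The closest known reaction type is the acid-promoted opening of 2,2-dialkyl oxetanes by hydrogen peroxide or by a tethered hydroperoxide, which runs with inversion at the tertiary carbon. The 1,2-dioxane closes in 6-exo-tet mode through a chair with the C3 side chain equatorial. C6 is the only stereocentre made: it becomes S by inversion of the R oxetane carbon, whose configuration is that of (R)-linalool, while C3 and Cα keep all their bonds. The step needs attack at C6 rather than at C2' and substitution rather than ionisation: the C4–C5 tether can only reach C6 (attack at C2' would mean an eight-membered ring), and the strain of the four-membered ring lets the tertiary C–O bond break in a tight transition state in ether before a free cation forms. The silyl ether and the product peroxide should tolerate the mild Lewis acid.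

Step 9
Reactants: 12 (3S,6S)-6-(2-hydroxyethyl)-6-methyl-3-[(2S)-1-(tert-butyldiphenylsilyloxy)propan-2-yl]-1,2-dioxane
Product: 13 (3S,6S)-6-methyl-6-(2-oxoethyl)-3-[(2S)-1-(tert-butyldiphenylsilyloxy)propan-2-yl]-1,2-dioxane
Conditions: Dess–Martin periodinane, CH2Cl2, 0 °C → rt
Reagents that add atoms: none
Why: Dess–Martin oxidation gives the aldehyde under non-basic, non-reducing conditions that leave the dialkyl peroxide and the silyl ether alone.

Step 10
Reactants: 13 (3S,6S)-6-methyl-6-(2-oxoethyl)-3-[(2S)-1-(tert-butyldiphenylsilyloxy)propan-2-yl]-1,2-dioxane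
Product: 14 (3S,6S)-6-allyl-6-methyl-3-[(2S)-1-(tert-butyldiphenylsilyloxy)propan-2-yl]-1,2-dioxane
Conditions: Ph3PCH3Br, KN(SiMe3)2, THF, 0 °C; then 13, −78 → 0 °C
Reagents that add atoms: methyltriphenylphosphonium bromide, C[P+](c1ccccc1)(c1ccccc1)c1ccccc1.[Br-] (the CH2 group)
Why: Wittig methylenation with the salt-free ylide at low temperature should add to the aldehyde faster than it enolises it (which would open the ring by β-elimination) or attacks the hindered O–O bond, and C6 is not touched.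

Step 11
Reactants: 15 dihydro-β-ionone
Product: 16 ethyl (2E)-3-methyl-5-(2,6,6-trimethylcyclohex-1-en-1-yl)pent-2-enoate
Conditions: (EtO)2P(O)CH2CO2Et, NaH, THF, 0 °C → reflux
Reagents that add atoms: triethyl phosphonoacetate, CCOC(=O)CP(=O)(OCC)OCC
Why: Horner–Wadsworth–Emmons olefination of the methyl ketone with the stabilised phosphonate anion favours the E trisubstituted enoate, and the minor Z isomer is to be removed by chromatography.

Step 12
Reactants: 16 ethyl (2E)-3-methyl-5-(2,6,6-trimethylcyclohex-1-en-1-yl)pent-2-enoate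
Product: 17 (2E)-3-methyl-5-(2,6,6-trimethylcyclohex-1-en-1-yl)pent-2-en-1-ol
Conditions: iBu2AlH, CH2Cl2, −78 °C
Reagents that add atoms: none
Why: 1,2-Reduction of the conjugated ester by the aluminium hydride gives the allylic alcohol with the E geometry unchanged.

Step 13
Reactants: 17 (2E)-3-methyl-5-(2,6,6-trimethylcyclohex-1-en-1-yl)pent-2-en-1-ol
Product: 18 [(2S,3S)-3-methyl-3-[2-(2,6,6-trimethylcyclohex-1-en-1-yl)ethyl]oxiran-2-yl]methanol
Conditions: Ti(OiPr)4 (cat.), L-(+)-diethyl tartrate (cat.), tBuOOH, 4 Å molecular sieves, CH2Cl2, −20 °C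
Reagents that add atoms: tert-butyl hydroperoxide, CC(C)(C)OO (epoxide oxygen)
Why: Sharpless asymmetric epoxidation acts only on the allylic alcohol (the tetrasubstituted ring alkene is not a substrate), and with L-(+)-diethyl tartrate an E 3,3-disubstituted allylic alcohol of the geraniol type gives the (2S,3S)-epoxide.

Step 14
Reactants: 18 [(2S,3S)-3-methyl-3-[2-(2,6,6-trimethylcyclohex-1-en-1-yl)ethyl]oxiran-2-yl]methanol
Product: 19 the primary iodide of 18, 3-(iodomethyl)-2-methyl-2-[2-(2,6,6-trimethylcyclohex-1-en-1-yl)ethyl]oxirane with both oxirane carbons configured as in 18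
Conditions: PPh3, I2, imidazole, THF, 0 °C
Reagents that add atoms: iodine, II
Why: Appel-type iodination replaces only the primary hydroxyl and leaves both oxirane carbons untouched.

Step 15
Reactants: 19 the primary iodide of 18
Product: 20 (3S)-3-methyl-5-(2,6,6-trimethylcyclohex-1-en-1-yl)pent-1-en-3-ol
Conditions: Zn dust, EtOH, reflux
Reagents that add atoms: none
Why: Zinc inserts into the C–I bond and β-elimination opens the oxirane (reductive elimination of a 2,3-epoxy iodide), giving the tertiary vinyl carbinol whose C–O bond and S configuration come unchanged from the quaternary epoxide carbon.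

Step 16
Reactants: 14 (3S,6S)-6-allyl-6-methyl-3-[(2S)-1-(tert-butyldiphenylsilyloxy)propan-2-yl]-1,2-dioxane; 20 (3S)-3-methyl-5-(2,6,6-trimethylcyclohex-1-en-1-yl)pent-1-en-3-ol (3 equiv)
Product: 21 (3S,6S)-6-[(2E,4S)-4-hydroxy-4-methyl-6-(2,6,6-trimethylcyclohex-1-en-1-yl)hex-2-en-1-yl]-6-methyl-3-[(2S)-1-(tert-butyldiphenylsilyloxy)propan-2-yl]-1,2-dioxane
Conditions: second-generation Hoveyda–Grubbs catalyst RuCl2(H2IMes)(=CH-C6H4-2-OiPr) (5–10 mol %), CH2Cl2, 40 °C
Reagents that add atoms: none
Why: Olefin cross-metathesis of a terminal allyl group with an unprotected tertiary vinyl carbinol, which homodimerises only slowly, favours the cross product, the bulky carbinol carbon enforces the E geometry, the tetrasubstituted ring alkene is inert, and dialkyl peroxides are tolerated by ruthenium alkylidenes.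

Step 17
Reactants: 21 (3S,6S)-6-[(2E,4S)-4-hydroxy-4-methyl-6-(2,6,6-trimethylcyclohex-1-en-1-yl)hex-2-en-1-yl]-6-methyl-3-[(2S)-1-(tert-butyldiphenylsilyloxy)propan-2-yl]-1,2-dioxane
Product: 22 (2S)-2-[(3S,6S)-6-[(2E,4S)-4-hydroxy-4-methyl-6-(2,6,6-trimethylcyclohex-1-en-1-yl)hex-2-en-1-yl]-6-methyl-1,2-dioxan-3-yl]propan-1-ol
Conditions: nBu4NF, AcOH, THF, 0 °C → rt
Reagents that add atoms: none
Why: Fluoride-induced desilylation, buffered with acetic acid so that the C3–H next to the peroxide is not exposed to strong base (Kornblum–DeLaMare fragmentation), frees the primary alcohol.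

Step 18
Reactants: 22 (2S)-2-[(3S,6S)-6-[(2E,4S)-4-hydroxy-4-methyl-6-(2,6,6-trimethylcyclohex-1-en-1-yl)hex-2-en-1-yl]-6-methyl-1,2-dioxan-3-yl]propan-1-ol
Product: 24 (2R)-2-[(3S,6S)-6-[(2E,4S)-4-hydroxy-4-methyl-6-(2,6,6-trimethylcyclohex-1-en-1-yl)hex-2-en-1-yl]-6-methyl-1,2-dioxan-3-yl]propanoic acid, via aldehyde 23 (not isolated)
Conditions: TEMPO (0.2 equiv), PhI(OAc)2 (2.2 equiv), MeCN–H2O, rt
Reagents that add atoms: water, O (second oxygen of the carboxyl group, through the aldehyde hydrate)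
Why: Oxoammonium-mediated oxidation takes the primary alcohol through the aldehyde hydrate to the acid under near-neutral conditions, which should spare the tertiary allylic alcohol, both alkenes and the peroxide and should not epimerise Cα (the descriptor changes from S to R only because CO2H outranks C3).

Compound list
1 | (R)-linalool, (3R)-3,7-dimethylocta-1,6-dien-3-ol | C=C[C@](C)(O)CCC=C(C)C | starting material
2 | (2E,6R)-2,6-dimethylocta-2,7-diene-1,6-diol | C=C[C@](C)(O)CC/C=C(\C)CO | intermediate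
3 | (3R,6E)-8-(tert-butyldiphenylsilyloxy)-3,7-dimethylocta-1,6-dien-3-ol | C=C[C@](C)(O)CC/C=C(\C)CO[Si](c1ccccc1)(c2ccccc2)C(C)(C)C | intermediate
4 | B-alkyl-9-BBN adduct of 3 (boron on C1, carbinol carbon as in 3) | C(C[C@](C)(O)CC/C=C(\C)CO[Si](c1ccccc1)(c2ccccc2)C(C)(C)C)B3C4CCCC3CCC4 | intermediate (not isolated)
5 | (3R,6E)-8-(tert-butyldiphenylsilyloxy)-3,7-dimethyloct-6-ene-1,3-diol | OCC[C@](C)(O)CC/C=C(\C)CO[Si](c1ccccc1)(c2ccccc2)C(C)(C)C | intermediate
6 | (3R,6E)-8-(tert-butyldiphenylsilyloxy)-3-hydroxy-3,7-dimethyloct-6-en-1-yl 4-methylbenzenesulfonate | Cc1ccc(cc1)S(=O)(=O)OCC[C@](C)(O)CC/C=C(\C)CO[Si](c2ccccc2)(c3ccccc3)C(C)(C)C | intermediate (not isolated)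
7 | (2R)-2-[(3E)-5-(tert-butyldiphenylsilyloxy)-4-methylpent-3-en-1-yl]-2-methyloxetane | C[C@]1(CCO1)CC/C=C(\C)CO[Si](c2ccccc2)(c3ccccc3)C(C)(C)C | intermediate
8 | isopinocampheyl alkylborane, boron on C3 of the chain of 9 | C[C@@H]1[C@@H](B[C@H](CC[C@]4(C)CCO4)[C@@H](C)CO[Si](c5ccccc5)(c6ccccc6)C(C)(C)C)C[C@H]2C[C@@H]1C2(C)C | intermediate (not isolated)
9 | (2S,3R)-1-(tert-butyldiphenylsilyloxy)-2-methyl-5-[(2R)-2-methyloxetan-2-yl]pentan-3-ol | C[C@]1(CCO1)CC[C@@H](O)[C@@H](C)CO[Si](c2ccccc2)(c3ccccc3)C(C)(C)C | intermediate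
10 | (2S,3R)-1-(tert-butyldiphenylsilyloxy)-2-methyl-5-[(2R)-2-methyloxetan-2-yl]pentan-3-yl 4-nitrobenzenesulfonate | C[C@]1(CCO1)CC[C@@H](OS(=O)(=O)c2ccc(cc2)[N+](=O)[O-])[C@@H](C)CO[Si](c3ccccc3)(c4ccccc4)C(C)(C)C | intermediate
11 | (2S,3S)-1-(tert-butyldiphenylsilyloxy)-3-hydroperoxy-2-methyl-5-[(2R)-2-methyloxetan-2-yl]pentane | C[C@]1(CCO1)CC[C@H](OO)[C@@H](C)CO[Si](c2ccccc2)(c3ccccc3)C(C)(C)C | intermediate
12 | (3S,6S)-6-(2-hydroxyethyl)-6-methyl-3-[(2S)-1-(tert-butyldiphenylsilyloxy)propan-2-yl]-1,2-dioxane | OCC[C@]1(C)CC[C@@H]([C@@H](C)CO[Si](c2ccccc2)(c3ccccc3)C(C)(C)C)OO1 | intermediate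
13 | (3S,6S)-6-methyl-6-(2-oxoethyl)-3-[(2S)-1-(tert-butyldiphenylsilyloxy)propan-2-yl]-1,2-dioxane | O=CC[C@]1(C)CC[C@@H]([C@@H](C)CO[Si](c2ccccc2)(c3ccccc3)C(C)(C)C)OO1 | intermediate
14 | (3S,6S)-6-allyl-6-methyl-3-[(2S)-1-(tert-butyldiphenylsilyloxy)propan-2-yl]-1,2-dioxane | C=CC[C@]1(C)CC[C@@H]([C@@H](C)CO[Si](c2ccccc2)(c3ccccc3)C(C)(C)C)OO1 | intermediate
15 | dihydro-β-ionone, 4-(2,6,6-trimethylcyclohex-1-en-1-yl)butan-2-one | CC1=C(CCC(C)=O)C(C)(C)CCC1 | starting material
16 | ethyl (2E)-3-methyl-5-(2,6,6-trimethylcyclohex-1-en-1-yl)pent-2-enoate | CCOC(=O)/C=C(\C)CCC1=C(C)CCCC1(C)C | intermediate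
17 | (2E)-3-methyl-5-(2,6,6-trimethylcyclohex-1-en-1-yl)pent-2-en-1-ol | OC/C=C(\C)CCC1=C(C)CCCC1(C)C | intermediate
18 | [(2S,3S)-3-methyl-3-[2-(2,6,6-trimethylcyclohex-1-en-1-yl)ethyl]oxiran-2-yl]methanol | CC1=C(CC[C@]2(C)O[C@H]2CO)C(C)(C)CCC1 | intermediate
19 | primary iodide of 18, 3-(iodomethyl)-2-methyl-2-[2-(2,6,6-trimethylcyclohex-1-en-1-yl)ethyl]oxirane, oxirane carbons as in 18 | CC1=C(CC[C@]2(C)O[C@H]2CI)C(C)(C)CCC1 | intermediate
20 | (3S)-3-methyl-5-(2,6,6-trimethylcyclohex-1-en-1-yl)pent-1-en-3-ol | CC1=C(CC[C@](C)(O)C=C)C(C)(C)CCC1 | intermediate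
21 | (3S,6S)-6-[(2E,4S)-4-hydroxy-4-methyl-6-(2,6,6-trimethylcyclohex-1-en-1-yl)hex-2-en-1-yl]-6-methyl-3-[(2S)-1-(tert-butyldiphenylsilyloxy)propan-2-yl]-1,2-dioxane | CC1=C(CC[C@](C)(O)/C=C/C[C@]2(C)CC[C@@H]([C@@H](C)CO[Si](c3ccccc3)(c4ccccc4)C(C)(C)C)OO2)C(C)(C)CCC1 | intermediate
22 | (2S)-2-[(3S,6S)-6-[(2E,4S)-4-hydroxy-4-methyl-6-(2,6,6-trimethylcyclohex-1-en-1-yl)hex-2-en-1-yl]-6-methyl-1,2-dioxan-3-yl]propan-1-ol | CC1=C(CC[C@](C)(O)/C=C/C[C@]2(C)CC[C@@H]([C@@H](C)CO)OO2)C(C)(C)CCC1 | intermediate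
23 | (2R)-2-[(3S,6S)-6-[(2E,4S)-4-hydroxy-4-methyl-6-(2,6,6-trimethylcyclohex-1-en-1-yl)hex-2-en-1-yl]-6-methyl-1,2-dioxan-3-yl]propanal | CC1=C(CC[C@](C)(O)/C=C/C[C@]2(C)CC[C@@H]([C@@H](C)C=O)OO2)C(C)(C)CCC1 | intermediate (not isolated)
24 | (2R)-2-[(3S,6S)-6-[(2E,4S)-4-hydroxy-4-methyl-6-(2,6,6-trimethylcyclohex-1-en-1-yl)hex-2-en-1-yl]-6-methyl-1,2-dioxan-3-yl]propanoic acid | CC1=C(CC[C@](C)(O)/C=C/C[C@]2(C)CC[C@@H]([C@@H](C)C(=O)O)OO2)C(C)(C)CCC1 | target

Total step count: 18. Longest linear sequence: 13 steps (steps 1–10 and 16–18, from (R)-linalool); the side chain 20 takes 5 steps (11–15) from dihydro-β-ionone.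

Steps most likely to fail

Step 7, displacement by hydrogen peroxide. Substitution at the β-branched secondary carbon may be too slow, so that E2 elimination, attack of the hydroperoxide anion on the sulfonyl or nitroaryl group, a second alkylation to a dialkyl peroxide, or participation of the oxetane oxygen take over. The fallback sets out from nosylate 10 and brings in the peroxide as a protected, singly alkylating nucleophile. 2-Methoxyprop-2-yl hydroperoxide with CsOH·H2O in DMF at 0 °C should displace the nosylate with inversion at C3 and give the peroxyketal (2S,3S)-1-(tert-butyldiphenylsilyloxy)-3-[(2-methoxypropan-2-yl)peroxy]-2-methyl-5-[(2R)-2-methyloxetan-2-yl]pentane F1. Brief treatment with aqueous acetic acid in THF should then remove the ketal as acetone and methanol and return to the route at hydroperoxide 11.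

Step 8, ring closure. The tethered hydroperoxide may not outrun ionisation of the activated oxetane, so that C6 loses its configuration or eliminates, or the secondary hydroperoxide may decompose under the acid. The fallback reverses the order of the two C–O bond formations and sets out from nosylate 10. Ethereal H2O2 in large excess with catalytic Me3SiOTf in Et2O at −78 → 0 °C should open the oxetane at C6 with inversion, the best documented form of this opening, and give the tertiary hydroperoxide (2S,3R,6S)-1-(tert-butyldiphenylsilyloxy)-6-hydroperoxy-8-hydroxy-2,6-dimethyloctan-3-yl 4-nitrobenzenesulfonate F2. KOtBu in THF at 0 °C should then let the hydroperoxide anion displace the C3 nosylate intramolecularly (6-exo-tet, inversion at C3, no cation possible at C6), and the route is rejoined at dioxane alcohol 12; steps 7 and 8 are both bypassed.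

Step 5, asymmetric hydroboration. Facial discrimination by the reagent on an acyclic trisubstituted alkene may be incomplete, which would leave a C3/Cα diastereomer of 9 that is hard to remove at this stage. The fallback makes the two centres by aldehyde crotylation and sets out from oxetane 7. Ozonolysis (O3, CH2Cl2, −78 °C; PPh3) should give 3-[(2R)-2-methyloxetan-2-yl]propanal F3. Roush crotylboration with the (E)-crotylboronate of diisopropyl (R,R)-tartrate (4 Å molecular sieves, toluene, −78 °C; no Lewis acid, so the oxetane is safe) should give the anti homoallylic alcohol (3R,4S)-4-methyl-1-[(2R)-2-methyloxetan-2-yl]hex-5-en-3-ol F4. Ozonolysis with NaBH4 work-up turns the vinyl group into CH2OH and gives (2S,3R)-2-methyl-5-[(2R)-2-methyloxetan-2-yl]pentane-1,3-diol F5. Selective silylation of the primary hydroxyl (TBDPSCl, imidazole, CH2Cl2, 0 °C) returns to the route at alcohol 9.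

Further compounds
F1 | step 7 | (2S,3S)-1-(tert-butyldiphenylsilyloxy)-3-[(2-methoxypropan-2-yl)peroxy]-2-methyl-5-[(2R)-2-methyloxetan-2-yl]pentane | C[C@]1(CCO1)CC[C@H](OOC(C)(C)OC)[C@@H](C)CO[Si](c2ccccc2)(c3ccccc3)C(C)(C)C
F2 | step 8 | (2S,3R,6S)-1-(tert-butyldiphenylsilyloxy)-6-hydroperoxy-8-hydroxy-2,6-dimethyloctan-3-yl 4-nitrobenzenesulfonate | OCC[C@@](C)(OO)CC[C@@H](OS(=O)(=O)c1ccc(cc1)[N+](=O)[O-])[C@@H](C)CO[Si](c2ccccc2)(c3ccccc3)C(C)(C)C
F3 | step 5 | 3-[(2R)-2-methyloxetan-2-yl]propanal | C[C@]1(CCO1)CCC=O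
F4 | step 5 | (3R,4S)-4-methyl-1-[(2R)-2-methyloxetan-2-yl]hex-5-en-3-ol | C[C@]1(CCO1)CC[C@@H](O)[C@@H](C)C=C
F5 | step 5 | (2S,3R)-2-methyl-5-[(2R)-2-methyloxetan-2-yl]pentane-1,3-diol | C[C@]1(CCO1)CC[C@@H](O)[C@@H](C)CO
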